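## Analysis of the target

Germacrane numbering is used, read along the SMILES: C13H2=C11, C12 (lactone C=O), O, C6, C5=C4(C15H3), C3(OH), C2=C1, C10(C14H3)(OH), C9H2, C8(O-angelate), C7. Ring A is the ten-membered carbocycle C1–C10 with a 1E and a 4Z alkene. Ring B is the α-methylene-γ-butyrolactone O–C6–C7–C11–C12, trans-fused at C6–C7. All five stereocentres are R. In the zigzag C5–C9, O6 and C11 are syn (trans-lactone), C11 and O8 are anti, and O8 and O10 are 1,3-anti. O3 and O6 lie on the same face of ring A across the Z alkene. The feature that decides the strategy is C3. It is the only atom of ring A whose two ring bonds both go to alkene carbons (C2 of C1=C2 and C4 of C4=C5). It is therefore a reduced divinyl ketone, that is alkenyl + C1 + alkenyl. A second feature is that the O6/C11/O8 pattern is what results when an anti-2,3-epoxy alcohol (O6; C7–C8 epoxide) is opened at C7 with inversion by C11. Several groups are sensitive: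
- the bis-allylic C3 carbinol ionises easily;
- the tertiary allylic C10 carbinol is labile;
- the C11=C13 acrylate is a Michael and hydride acceptor;
- the angelate isomerises easily to the tiglate;
- any Z-γ-hydroxy enone or enal collapses to a furan.

The synthesis is hard because a strained ring with one E and one Z alkene must be closed, and because the C7/C8 relation is the opposite of what closed-transition-state allylations deliver.

## Retrosynthetic reasoning

**C11=C13 (24 ⇒ 22 + 23).** The exocyclic methylene is cut last. In the forward sense a Horner–Wadsworth–Emmons olefination of the α-phosphono lactone 22 with 23 unmasks it under mild base. The acrylate is thus absent during the palladium and hydride steps, where it would be the most vulnerable group.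

**C3–H (22 ⇒ 21).** The carbinol is traced back to the cross-conjugated dienone 21. The forward step is a reagent-controlled 1,2-reduction. It has to distinguish the α-methyl Z-alkenyl side (C4) from the unsubstituted E-alkenyl side (C2).

**C2–C3 and C3–C4 (21 ⇒ 19 + 20).** Both ring bonds of C3 are cut at once and C3 is excised as 20. Any single cut next to C3 would need a Z-enal or a Z-alkenoyl derivative with its geometry at risk. The double cut leaves two configurationally robust termini, a Z-alkenyl iodide at C4 and an E-alkenylstannane at C2, on the open-chain lactone 19. The forward carbonylative Stille coupling has to close ring A, insert one carbon and keep both geometries.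

**O8–acyl (19 ⇒ 16 + 17).** The angelate is attached before ring closure, so that no free secondary hydroxyl can intercept the acylpalladium species. It is attached after O8 has been set free in the lactone-forming step.

**C7–C11 and O6–C12 (16 ⇒ 15 ⇒ 13 + 14).** Ring B is cut at C7–C11, not at the usual C6–C7. The nucleophilic carbon C11 is tethered to O6 as the phosphonoacetate 15 and opens the C7–C8 epoxide at C7. The tether fixes the regiochemistry (five-membered ring). The inversion fixes the C7 configuration, O8 is liberated with its configuration intact, and the phosphonate stays on as the mask for C13.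

**C7–O and C8–O (13 ⇒ 12).** The anti-epoxy alcohol 13 comes from the E-allylic alcohol 12 by Sharpless asymmetric epoxidation. Run as a kinetic resolution, it also selects the C6 configuration. C6, C7 and C8 are thus fixed as a group in one catalytic event.

**C7=C8 (12 ⇒ 6 + 11).** The E alkene is cut by cross-metathesis into two fragments of similar size, each two steps from commercial material. Fragment 6 carries C10 and the stannane. Fragment 11 carries the Z-iodoalkene.

**Fragments.** 6 comes from the stannyl enone 4 and 5 by catalytic asymmetric allylboration, which sets C10. 4 comes from the two-carbon linchpin 1 (C1=C2) and 2 (C10, C14). 11 comes from the enynol 9 by hydroxyl-directed trans-hydroalumination and iodination, which sets the 4Z geometry. 9 comes from 7 and 8.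

## Alternatives that were turned down

**Alternative 1:** the textbook cut, C6–C7 together with O–C12.
- **Forward step.** An intramolecular Barbier or Nozaki–Hiyama allylation (Zn or CrCl2) joins the Z-enal and the 2-(bromomethyl)enoate in the seco compound A1. It closes ring A and, by lactonisation, ring B.
- **Lactone fusion.** The more stable geometry of a 2-alkoxycarbonylallyl metal has C8 cis to the metal-bearing CH2. A closed six-membered transition state then leads to the 6,7-cis lactone.
- **C7/C8 relation.** The required relation demands attack on the more hindered face of the allyl unit.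
- **Aldehyde.** It is a Z-enal, which isomerises readily to the E isomer.
- **Step economy.** C3, C8 and C10 would all have to be in place in one long linear chain before the decisive step.

**Alternative 2:** cut C1=C2.
- **Forward step.** Ring-closing metathesis of the tetraene A2.
- **Hindrance.** The alkene to be formed lies between the fully substituted C10 and the C3 carbinol, so both partners are sluggish.
- **Geometry.** Ten-membered rings made by metathesis favour the Z alkene or dimers, whereas the target needs 1E.
- **Competing sites.** The divinyl carbinol at C3 and the C11=C13 acrylate offer competing metathesis and isomerisation pathways.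
- **Step economy.** A2 needs the same stereocentres as the chosen precursor plus C3.

**Alternative 3:** cut C2–C3 only.
- **Forward step.** A Nozaki–Hiyama–Kishi closure (CrCl2, catalytic NiCl2) joins the E-alkenyl iodide and the Z-enal in A3.
- **Economy.** It forms one bond where the chosen step forms two.
- **Substrate.** A3 needs the γ-acyloxy Z-enal, which is prone to Z→E isomerisation and to vinylogous elimination of the lactone carboxylate.
- **Stereocontrol.** C3 is formed without an element of control.
- **Step economy.** C3 must be brought in by extra steps on a substrate that already contains the acrylate.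

Key step: step 10

Assumption: the (R)-diol of step 2 is taken to deliver the allyl group to the face of 4 that gives (R)-6, by analogy with aryl and alkenyl methyl ketones. If the sense is opposite, the (S)-diol is used and nothing else changes.

## Steps

Step 1
Reactants: 1 (E)-1,2-bis(tributylstannyl)ethene; 2 N-methoxy-N-methylacetamide
Product: 4 (E)-4-(tributylstannyl)but-3-en-2-one, via (E)-2-(tributylstannyl)vinyllithium 3 (not isolated)
Conditions: n-BuLi (1.0 equiv), THF, −78 °C; then 2, −78 → 0 °C
Reagents that add atoms: none
Why: Tin–lithium exchange on the symmetrical distannane is stereoretentive and stops after one exchange, and the alkenyllithium acylates the amide without over-addition (Weinreb ketone synthesis); the 1E alkene of the target is bought with 1.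

Step 2
Reactants: 4 (E)-4-(tributylstannyl)but-3-en-2-one; 5 2-allyl-1,3,2-dioxaborinane
Product: 6 (1E,3R)-3-methyl-1-(tributylstannyl)hexa-1,5-dien-3-ol
Conditions: (R)-3,3'-dibromo-BINOL (5 mol %), t-BuOH (2 equiv), toluene, 23 °C
Reagents that add atoms: none
Why: Diol-catalysed asymmetric allylboration of a methyl alkenyl ketone runs through a closed chair transition state in which the catalyst-bound boronate distinguishes the alkenyl from the methyl group; this sets C10 (R), and only 1,2-addition is expected.

Step 3
Reactants: 7 acrolein; 8 prop-1-yn-1-ylmagnesium bromide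
Product: 9 rac-hex-1-en-4-yn-3-ol
Conditions: THF, −78 → 0 °C
Reagents that add atoms: none
Why: This is a 1,2-addition of an alkynyl Grignard reagent to an enal; the carbinol (future C6) is left racemic on purpose because step 6 selects its configuration.

Step 4
Reactants: 9 rac-hex-1-en-4-yn-3-ol
Product: 11 rac-(4Z)-5-iodohexa-1,4-dien-3-ol, via cyclic sodium alkenylaluminate 10 (not isolated)
Conditions: NaAlH2(OCH2CH2OMe)2 (1.6 equiv), Et2O, 0 → 23 °C; EtOAc; then I2, THF, −78 °C
Reagents that add atoms: iodine, II
Why: Hydroxyl-directed trans-hydroalumination of the propargylic alcohol places aluminium on the distal alkyne carbon within the five-membered aluminate 10, and iodinolysis with retention gives the iodide cis to the carbinol carbon; this is the 4Z geometry of the target, and the isolated vinyl group is not reduced.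

Step 5
Reactants: 6 (1E,3R)-3-methyl-1-(tributylstannyl)hexa-1,5-dien-3-ol; 11 rac-(4Z)-5-iodohexa-1,4-dien-3-ol
Product: 12 (1E,3R,5E,7RS,8Z)-9-iodo-3-methyl-1-(tributylstannyl)deca-1,5,8-triene-3,7-diol (both C6 epimers)
Conditions: second-generation Hoveyda–Grubbs catalyst, RuCl2(H2IMes)(=CH-C6H4-2-OiPr) (5 mol %), 11 (2 equiv), CH2Cl2, 40 °C
Reagents that add atoms: none
Why: Cross-metathesis of an unhindered terminal alkene with a secondary allylic alcohol is E-selective; the trisubstituted iodoalkene and the stannyl alkene next to the quaternary C10 are too hindered to take part.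

Step 6
Reactants: 12 (1E,3R,5E,7RS,8Z)-9-iodo-3-methyl-1-(tributylstannyl)deca-1,5,8-triene-3,7-diol
Product: 13 (1E,3R,5R,6R,7R,8Z)-5,6-epoxy-9-iodo-3-methyl-1-(tributylstannyl)deca-1,8-diene-3,7-diol
Conditions: Ti(OiPr)4 (0.2 equiv), D-(−)-diisopropyl tartrate (0.25 equiv), t-BuOOH (0.55 equiv), 4 Å molecular sieves, CH2Cl2, −20 °C
Reagents that add atoms: tert-butyl hydroperoxide, CC(C)(C)OO
Why: In a Sharpless asymmetric epoxidation run as a kinetic resolution with the D-(−)-tartrate, only the C6 epimer with the target configuration is matched for C7=C8 and gives the anti (erythro) epoxy alcohol, so C6 is selected and C7–O and C8–O are set in one event, while the other epimer of 12 stays unchanged and is separated. In the matched epimer the Z-iodoalkene is mismatched and electron-poor, and tertiary allylic alcohols are poor substrates.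

Step 7
Reactants: 13 (1E,3R,5R,6R,7R,8Z)-5,6-epoxy-9-iodo-3-methyl-1-(tributylstannyl)deca-1,8-diene-3,7-diol; 14 2-(diethoxyphosphoryl)acetic acid
Product: 15 (1E,3R,5R,6S,7R,8Z)-5,6-epoxy-3-hydroxy-9-iodo-3-methyl-1-(tributylstannyl)deca-1,8-dien-7-yl 2-(diethoxyphosphoryl)acetate
Conditions: DCC, DMAP (5 mol %), CH2Cl2, 0 → 23 °C
Reagents that add atoms: none
Why: In this Steglich esterification the secondary C6–OH is acylated while the tertiary C10–OH is inert, and no stereocentre is touched (the descriptor at C7 changes only through the priority rules).

Step 8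
Reactants: 15 (1E,3R,5R,6S,7R,8Z)-5,6-epoxy-3-hydroxy-9-iodo-3-methyl-1-(tributylstannyl)deca-1,8-dien-7-yl 2-(diethoxyphosphoryl)acetate
Product: 16 diethyl {(4R,5S)-4-[(1R,3R,4E)-1,3-dihydroxy-3-methyl-5-(tributylstannyl)pent-4-en-1-yl]-5-[(1Z)-2-iodoprop-1-en-1-yl]-2-oxooxolan-3-yl}phosphonate (C11 epimers)
Conditions: LiCl (3 equiv), DBU (1.2 equiv), MeCN, 23 → 50 °C
Reagents that add atoms: none
Why: The lithium-chelated phosphonoacetate carbanion opens the epoxide at C7 by 5-exo-tet SN2 attack, the intramolecular form of the known epoxide opening by phosphonoacetate anions, with the tether geometry of carbamate-directed C2 opening of 2,3-epoxy alcohols and of tethered phosphonoacetate Michael cyclisations. Inversion at C7 turns the anti-epoxy alcohol into the trans-lactone (O6/C11 syn) and frees O8 with the target configuration (C11/O8 anti). Proton transfer from C11–H to the C8 alkoxide parks the product as the stabilised carbanion, which suppresses translactonisation.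

Step 9
Reactants: 16 diethyl {(4R,5S)-4-[(1R,3R,4E)-1,3-dihydroxy-3-methyl-5-(tributylstannyl)pent-4-en-1-yl]-5-[(1Z)-2-iodoprop-1-en-1-yl]-2-oxooxolan-3-yl}phosphonate; 17 angelic acid, (2Z)-2-methylbut-2-enoic acid
Product: 19 (1R,3R,4E)-1-{(2S,3R)-4-(diethoxyphosphoryl)-2-[(1Z)-2-iodoprop-1-en-1-yl]-5-oxooxolan-3-yl}-3-hydroxy-3-methyl-5-(tributylstannyl)pent-4-en-1-yl (2Z)-2-methylbut-2-enoate, via angelic 2,4,6-trichlorobenzoic anhydride 18 (not isolated)
Conditions: 17, 2,4,6-trichlorobenzoyl chloride, Et3N, toluene, 23 °C; then 16, 80 °C
Reagents that add atoms: none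
Why: Yamaguchi-type mixed-anhydride acylation without a nucleophilic catalyst is the standard way to make angelates without Z→E isomerisation; only the secondary C8–OH reacts, and the tertiary C10–OH stays free.

Step 10
Reactants: 19 (1R,3R,4E)-1-{(2S,3R)-4-(diethoxyphosphoryl)-2-[(1Z)-2-iodoprop-1-en-1-yl]-5-oxooxolan-3-yl}-3-hydroxy-3-methyl-5-(tributylstannyl)pent-4-en-1-yl (2Z)-2-methylbut-2-enoate; 20 carbon monoxide
Product: 21 diethyl [(1E,4Z,6R,7R,8R,10R)-8-angeloyloxy-10-hydroxy-3-oxogermacra-1,4-dien-12,6-olid-11-yl]phosphonate (C11 epimers)
Conditions: Pd2(dba)3 (10 mol %), AsPh3 (40 mol %), 20 (3 bar), THF, 50 °C, slow addition of 19 to a final 1 mM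
Reagents that add atoms: none
Why: Zerovalent palladium inserts into the C4–I bond of 19 with retention, 20 inserts to give the (Z)-alkenoylpalladium iodide, the E-alkenylstannane at C2 transmetalates intramolecularly and reductive elimination forms C2–C3, so that C3–C4 and C2–C3 are made in one operation and C3 is supplied by 20. The closest known reaction type is the carbonylative Stille coupling of alkenyl iodides with alkenylstannanes to divinyl ketones, including its use as the macrocycle-forming step for medium and large ring dienones. Ring A is closed end to end in a [9+1] mode by reductive elimination from an eleven-membered acyl(alkenyl)palladacycle; ring B is already present and acts as a turn element, because the trans-lactone holds the C6 and C7 side chains gauche and the Z alkene points C4 back towards the chain. No stereocentre is formed; the two alkene geometries (1E from 1, 4Z from step 4) are carried over with retention and are then locked by the ring. Insertion of 20 has to beat direct coupling: direct coupling would give a far more strained nine-membered (E,Z)-diene ring, and pressure of 20 with the weakly donating AsPh3 favours insertion before transmetalation. Cyclisation has to beat oligomerisation, which slow addition to high dilution secures. The acylpalladium must find no other partner: C11 carries the phosphonate and not yet the methylene group (no acylpalladation of an acrylate), O6 and O8 are acylated (no furan from a Z-γ-hydroxy enone, no lactone trap) and the free C10–OH is tertiary.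

Step 11
Reactants: 21 diethyl [(1E,4Z,6R,7R,8R,10R)-8-angeloyloxy-10-hydroxy-3-oxogermacra-1,4-dien-12,6-olid-11-yl]phosphonate
Product: 22 diethyl [(1E,3R,4Z,6R,7R,8R,10R)-8-angeloyloxy-3,10-dihydroxygermacra-1,4-dien-12,6-olid-11-yl]phosphonate (C11 epimers)
Conditions: (S)-2-methyl-CBS-oxazaborolidine (20 mol %), catecholborane (3 equiv), toluene, −78 °C
Reagents that add atoms: none
Why: In the Corey–Bakshi–Shibata 1,2-reduction the α-methyl Z-alkenyl side (C4) acts as the large group and the E-CH=CH side (C2) as the small group, so the (S)-catalyst should give the 3R carbinol; with C13 still masked there is no acrylate that could be reduced in a conjugate sense.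

Step 12
Reactants: 22 diethyl [(1E,3R,4Z,6R,7R,8R,10R)-8-angeloyloxy-3,10-dihydroxygermacra-1,4-dien-12,6-olid-11-yl]phosphonate; 23 formaldehyde
Product: 24 (1E,3R,4Z,6R,7R,8R,10R)-8-angeloyloxy-3,10-dihydroxygermacra-1,4,11(13)-trien-12,6-olide (target)
Conditions: K2CO3 (2 equiv), 37 % aq. 23, THF, 0 → 23 °C
Reagents that add atoms: none
Why: Horner–Wadsworth–Emmons olefination of an α-phosphono lactone with formaldehyde is a standard mild entry to α-methylene lactones; both C11 epimers converge, and the carbonate base should leave the angelate, the carbinols and C7 untouched.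

## Compound list

1 | (E)-1,2-bis(tributylstannyl)ethene | CCCC[Sn](CCCC)(CCCC)/C=C/[Sn](CCCC)(CCCC)CCCC | starting material
2 | N-methoxy-N-methylacetamide | CC(=O)N(C)OC | starting material
3 | (E)-2-(tributylstannyl)vinyllithium | [Li]/C=C/[Sn](CCCC)(CCCC)CCCC | intermediate
4 | (E)-4-(tributylstannyl)but-3-en-2-one | CC(=O)/C=C/[Sn](CCCC)(CCCC)CCCC | intermediate
5 | 2-allyl-1,3,2-dioxaborinane | C=CCB1OCCCO1 | starting material
6 | (1E,3R)-3-methyl-1-(tributylstannyl)hexa-1,5-dien-3-ol | CCCC[Sn](CCCC)(CCCC)/C=C/[C@](C)(O)CC=C | intermediate
7 | acrolein | C=CC=O | starting material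
8 | prop-1-yn-1-ylmagnesium bromide | CC#C[Mg]Br | starting material
9 | rac-hex-1-en-4-yn-3-ol | C=CC(O)C#CC | intermediate
10 | cyclic sodium alkenylaluminate from 9 | C=CC1C=C(C)[Al-](OCCOC)(OCCOC)O1.[Na+] | intermediate
11 | rac-(4Z)-5-iodohexa-1,4-dien-3-ol | C=CC(O)/C=C(/C)I | intermediate
12 | (1E,3R,5E,7RS,8Z)-9-iodo-3-methyl-1-(tributylstannyl)deca-1,5,8-triene-3,7-diol | CCCC[Sn](CCCC)(CCCC)/C=C/[C@](C)(O)C/C=C/C(O)/C=C(/C)I | intermediate
13 | (1E,3R,5R,6R,7R,8Z)-5,6-epoxy-9-iodo-3-methyl-1-(tributylstannyl)deca-1,8-diene-3,7-diol | CCCC[Sn](CCCC)(CCCC)/C=C/[C@](C)(O)C[C@H]1O[C@@H]1[C@H](O)/C=C(/C)I | intermediate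
14 | 2-(diethoxyphosphoryl)acetic acid | CCOP(=O)(CC(=O)O)OCC | starting material
15 | phosphonoacetate of 13 at O6 | CCCC[Sn](CCCC)(CCCC)/C=C/[C@](C)(O)C[C@H]1O[C@@H]1[C@H](OC(=O)CP(=O)(OCC)OCC)/C=C(/C)I | intermediate
16 | α-phosphono trans-lactone with free C8–OH (C11 epimers) | CCCC[Sn](CCCC)(CCCC)/C=C/[C@](C)(O)C[C@@H](O)[C@H]1C(P(=O)(OCC)OCC)C(=O)O[C@@H]1/C=C(/C)I | intermediate
17 | angelic acid | C/C=C(/C)C(=O)O | starting material
18 | angelic 2,4,6-trichlorobenzoic anhydride | C/C=C(/C)C(=O)OC(=O)c1c(Cl)cc(Cl)cc1Cl | intermediate
19 | 8-O-angelate of 16 (seco iodide/stannane) | CCCC[Sn](CCCC)(CCCC)/C=C/[C@](C)(O)C[C@@H](OC(=O)/C(C)=C\C)[C@H]1C(P(=O)(OCC)OCC)C(=O)O[C@@H]1/C=C(/C)I | intermediate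
20 | carbon monoxide | [C-]#[O+] | starting material
21 | macrocyclic 3-oxo-1,4-diene phosphonate (C11 epimers) | CCOP(=O)(OCC)C1C(=O)O[C@@H]2/C=C(/C)C(=O)/C=C/[C@](C)(O)C[C@@H](OC(=O)/C(C)=C\C)[C@@H]12 | intermediate
22 | macrocyclic (3R)-carbinol phosphonate (C11 epimers) | CCOP(=O)(OCC)C1C(=O)O[C@@H]2/C=C(/C)[C@H](O)/C=C/[C@](C)(O)C[C@@H](OC(=O)/C(C)=C\C)[C@@H]12 | intermediate
23 | formaldehyde | C=O | starting material
24 | (1E,3R,4Z,6R,7R,8R,10R)-8-angeloyloxy-3,10-dihydroxygermacra-1,4,11(13)-trien-12,6-olide | C=C1C(=O)O[C@@H]2/C=C(/C)[C@H](O)/C=C/[C@](C)(O)C[C@@H](OC(=O)/C(C)=C\C)[C@@H]12 | target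

## Step count and least certain steps

Total step count: 12. Longest linear sequence: 10 (steps 1, 2, 5–12 or steps 3, 4, 5–12). Because step 6 is a resolution, at most half of 12 can be carried forward.

**Step 10 (key step).**
- **What may go wrong.** Transmetalation within the strained eleven-membered palladacycle may be slower than intermolecular transmetalation or protodestannylation, which would lead to oligomerisation. The Z-alkenoylpalladium may isomerise before it couples. Zerovalent palladium may ionise the allylic C6–O bond of the product.
- **Fallback.** It closes the ring at C3–C4 only and brings C3 in beforehand. It sets out from 19. Chemoselective ozonolysis of the electron-rich stannyl alkene (O3, CH2Cl2, −78 °C; Me2S) gives the α-hydroxy aldehyde F1. A Wittig reaction with (triphenylphosphoranylidene)acetaldehyde gives the E-enal F2, which carries a new C2 and C3. A Nozaki–Hiyama–Kishi closure (CrCl2, catalytic NiCl2, DMSO/THF, high dilution) between C4–I and the C3 aldehyde gives 22 together with its C3 epimer F3. F3 is oxidised with MnO2 to 21 and re-enters at step 11. The fallback comes back to the route at 22.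

**Step 8.**
- **What may go wrong.** After ring opening, the C8 alkoxide may attack phosphorus before it is protonated. Phosphoryl transfer from C11 to O8 and closure of a three-membered ring would follow, as in the phosphonate cyclopropanation of epoxides. The SN2 step itself may also be slow, because the ester tether prefers the extended conformation.
- **Fallback.** It gives up the phosphonate as a long-lived mask. It sets out from 15. The opening is run in the presence of paraformaldehyde (LiCl, DBU, MeCN), so that the carbanion is olefinated as soon as the lactone has formed (telescoped cyclisation/olefination). This gives the α-methylene lactone diol F4. Acylation as in step 9 gives the angelate F5. Carbonylative closure as in step 10 gives the 3-oxo trienolide F6. The reduction of step 11 leads to 24, where the fallback comes back to the route.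

**Step 6.**
- **What may go wrong.** The free tertiary C10–OH binds titanium and may direct oxygen transfer to the electron-rich stannyl alkene. It may also erode the rate difference between the two C6 epimers.
- **Fallback.** It removes the second directing group. It sets out from 6. Silylation (Et3SiOTf, 2,6-lutidine) gives the triethylsilyl ether F7. Cross-metathesis with 11 as in step 5 gives the mono-alcohol F8. Epoxidation as in step 6 gives the silylated epoxy alcohol F9. Buffered fluoride (Bu4NF, AcOH) returns 13, where the fallback comes back to the route.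

**Step 11.**
- **What may go wrong.** Facial selectivity may be poor. In the ring only the outer face of the C3 carbonyl is open, and this intrinsic bias may oppose the catalyst. The size difference between the two alkenyl groups is also modest.
- **Fallback.** An enzymatic reduction of 21 to 22 with an NADPH-dependent ketoreductase (short-chain dehydrogenase/reductase class) chosen from a panel with glucose dehydrogenase recycling. It sets out from 21, comes back at 22 and makes no new compound.

## Further compounds

F1 | step 10 | C1 α-hydroxy aldehyde from ozonolysis of 19 | O=C[C@](C)(O)C[C@@H](OC(=O)/C(C)=C\C)[C@H]1C(P(=O)(OCC)OCC)C(=O)O[C@@H]1/C=C(/C)I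
F2 | step 10 | (1E)-enal with C3 as aldehyde and C4 iodide | O=C/C=C/[C@](C)(O)C[C@@H](OC(=O)/C(C)=C\C)[C@H]1C(P(=O)(OCC)OCC)C(=O)O[C@@H]1/C=C(/C)I
F3 | step 10 | C3 epimer of 22 | CCOP(=O)(OCC)C1C(=O)O[C@@H]2/C=C(/C)[C@@H](O)/C=C/[C@](C)(O)C[C@@H](OC(=O)/C(C)=C\C)[C@@H]12
F4 | step 8 | α-methylene trans-lactone diol (iodide/stannane) | CCCC[Sn](CCCC)(CCCC)/C=C/[C@](C)(O)C[C@@H](O)[C@H]1C(=C)C(=O)O[C@@H]1/C=C(/C)I
F5 | step 8 | 8-O-angelate of F4 | CCCC[Sn](CCCC)(CCCC)/C=C/[C@](C)(O)C[C@@H](OC(=O)/C(C)=C\C)[C@H]1C(=C)C(=O)O[C@@H]1/C=C(/C)I
F6 | step 8 | 3-oxo analogue of 24 | C=C1C(=O)O[C@@H]2/C=C(/C)C(=O)/C=C/[C@](C)(O)C[C@@H](OC(=O)/C(C)=C\C)[C@@H]12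
F7 | step 6 | triethylsilyl ether of 6 | CCCC[Sn](CCCC)(CCCC)/C=C/[C@](C)(O[Si](CC)(CC)CC)CC=C
F8 | step 6 | 10-O-triethylsilyl ether of 12 (both C6 epimers) | CCCC[Sn](CCCC)(CCCC)/C=C/[C@](C)(O[Si](CC)(CC)CC)C/C=C/C(O)/C=C(/C)I
F9 | step 6 | 10-O-triethylsilyl ether of 13 | CCCC[Sn](CCCC)(CCCC)/C=C/[C@](C)(O[Si](CC)(CC)CC)C[C@H]1O[C@@H]1[C@H](O)/C=C(/C)I
F0 | step 11 | none | none
A1 | alternative 1 | seco Z-enal / (Z)-2-(bromomethyl)enoate, 3-O-TBS | O=C/C=C(/C)[C@H](O[Si](C)(C)C(C)(C)C)/C=C/[C@](C)(O)C[C@@H](OC(=O)/C(C)=C\C)/C=C(\CBr)C(=O)OC
A2 | alternative 2 | 1,2-seco tetraene for ring-closing metathesis | C=C1C(=O)O[C@H](/C=C(/C)[C@H](O)C=C)[C@H]1[C@@H](C[C@@](C)(O)C=C)OC(=O)/C(C)=C\C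
A3 | alternative 3 | 2,3-seco Z-enal / E-alkenyl iodide | C=C1C(=O)O[C@H](/C=C(/C)C=O)[C@H]1[C@@H](C[C@@](C)(O)/C=C/I)OC(=O)/C(C)=C\C
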